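## Retrosynthetic overview

1. Target 36 ⇐ phenol desilylation of 35 ⇐ epoxidation of C8=C9 in 34 ⇐ late ester coupling of diol 33 with acid chloride 22 (17 non-hydrogen atoms each).
2. Diol 33 ⇐ chelation-controlled reduction of β-hydroxy ketone 31 ⇐ N–O cleavage of tricyclic isoxazoline 29.
3. 29 ⇐ intramolecular nitrile oxide cycloaddition of 28: the seven-membered ring and the isoxazoline form together on the existing cyclopentene, and the tether from C1 fixes C5 and C4.
4. Cycloaddition precursor ⇐ Negishi coupling of neopentylzinc 24 (C11 half; C1 set by asymmetric conjugate methylation of enone 3) with (Z)-vinyl iodide 17 (C6–C9 half, from propargyl alcohol and 1,3-dithiane).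
5. Ring order: cyclopentene (from 1) → seven-membered ring plus isoxazoline in one step → epoxide last.

Assumption: the SMILES is read as the cis-fused hydroazulene (C1–CH3 and H-5 on the same face) with 1S,4R,5S,6R,8R,9S configuration. Names use daucane locants: C1 methyl-bearing ring-fusion carbon, C2/C3 CH2, C4 isopropyl carbinol, C5 ring-fusion CH, C6 ester carbon, C7 CH2, C8 methyl-bearing carbon, C9, C10 CH2.

## Route

**Step 1**
Reactants: 1 3-methoxycyclopent-2-en-1-one
Product: 3 3-[(methoxymethoxy)methyl]cyclopent-2-en-1-one, via lithium alkoxide adduct 2 (not isolated)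
Conditions: Bu3SnCH2OCH2OMe, n-BuLi, THF, −78 °C; add 1, −78 → 0 °C; then 1 M aq. HCl, 0 °C
Reagents that add atoms: tributyl[(methoxymethoxy)methyl]stannane CCCC[Sn](CCCC)(CCCC)COCOC; water O
Why: Stork–Danheiser sequence: 1,2-addition of the α-alkoxy organolithium to the vinylogous ester, then acid hydrolysis/dehydration, transposes the enone and places the future C10 on the β-carbon; no stereocentre is formed.

**Step 2**
Reactants: 3 3-[(methoxymethoxy)methyl]cyclopent-2-en-1-one
Product: 6 (3R)-3-[(methoxymethoxy)methyl]-3-methylcyclopent-1-en-1-yl trifluoromethanesulfonate, via dimethylaluminium enolate 4 (not isolated), via lithium aluminate enolate 5 (not isolated)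
Conditions: Me3Al (1.4 equiv), Cu(O2C-C4H3S) (copper thiophene-2-carboxylate, 5 mol%), chiral phosphinamine Ph2P–N[CH(CH3)(2-naphthyl)]2 (5.5 mol%, the enantiomer that gives (R)-6), Et2O, −30 °C; then THF, MeLi, −78 °C; PhNTf2, −78 °C → rt
Reagents that add atoms: trimethylaluminium C[Al](C)C; N-phenylbis(trifluoromethanesulfonimide) O=S(=O)(N(c1ccccc1)S(=O)(=O)C(F)(F)F)C(F)(F)F
Why: Copper-catalysed asymmetric conjugate addition of Me3Al sets the C1 quaternary stereocentre under ligand control, and O-triflation of the regiodefined, ate-activated enolate fixes the double bond between C4 and C5.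

**Step 3**
Reactants: 6 (3R)-3-[(methoxymethoxy)methyl]-3-methylcyclopent-1-en-1-yl trifluoromethanesulfonate
Product: 7 (3R)-3-(hydroxymethyl)-3-methylcyclopent-1-en-1-yl trifluoromethanesulfonate
Conditions: conc. HCl (cat.), MeOH, 40 °C
Reagents that add atoms: none
Why: Acid-catalysed acetal exchange removes the MOM group while the electron-poor vinyl triflate is inert, so the acid step is done before the acid-sensitive trisubstituted alkene exists.

**Step 4**
Reactants: 7 (3R)-3-(hydroxymethyl)-3-methylcyclopent-1-en-1-yl trifluoromethanesulfonate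
Product: 8 [(1R)-1-methyl-3-(propan-2-yl)cyclopent-2-en-1-yl]methanol
Conditions: i-PrMgCl (2.6 equiv), Fe(acac)3 (5 mol%), THF/NMP, −20 → 0 °C
Reagents that add atoms: isopropylmagnesium chloride CC(C)[Mg]Cl
Why: Iron-catalysed Kumada cross-coupling of the alkenyl triflate with the secondary Grignard reagent (the first equivalent deprotonates the OH) puts isopropyl on C4 without moving the double bond or touching C1.

**Step 5**
Reactants: 8 [(1R)-1-methyl-3-(propan-2-yl)cyclopent-2-en-1-yl]methanol
Product: 9 (3R)-3-(iodomethyl)-3-methyl-1-(propan-2-yl)cyclopent-1-ene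
Conditions: I2, PPh3, imidazole, toluene, 80 °C
Reagents that add atoms: iodine II
Why: Appel-type iodination via the alkoxyphosphonium ion and SN2 displacement by iodide in a non-ionising solvent; the stereocentre is not involved.

**Step 6**
Reactants: 10 prop-2-yn-1-ol
Product: 12 (2Z)-3-iodo-2-methylprop-2-en-1-ol, via alkenylmagnesium bromide 11 (not isolated)
Conditions: MeMgBr (2.5 equiv), CuI (10 mol%), THF, −10 °C → rt; then I2, −10 °C; aq. NH4Cl
Reagents that add atoms: methylmagnesium bromide C[Mg]Br; iodine II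
Why: Alkoxide-directed, copper-catalysed anti-carbomagnesiation puts CH3 on C8 and magnesium on C9 cis to the CH2O group, and iodinolysis with retention gives the Z-vinyl iodide.

**Step 7**
Reactants: 12 (2Z)-3-iodo-2-methylprop-2-en-1-ol
Product: 13 (1Z)-3-bromo-1-iodo-2-methylprop-1-ene
Conditions: CBr4, PPh3, CH2Cl2, 0 °C
Reagents that add atoms: carbon tetrabromide BrC(Br)(Br)Br
Why: Appel bromination of the primary allylic alcohol by SN2 displacement keeps the alkene geometry.

**Step 8**
Reactants: 14 1,3-dithiane; 13 (1Z)-3-bromo-1-iodo-2-methylprop-1-ene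
Product: 16 2-[(2Z)-3-iodo-2-methylprop-2-en-1-yl]-1,3-dithiane, via 2-lithio-1,3-dithiane 15 (not isolated)
Conditions: n-BuLi, THF, −30 °C; then 13, −78 → −20 °C
Reagents that add atoms: none
Why: Corey–Seebach alkylation: the dithianyl anion (C6 as a masked aldehyde) displaces the allylic bromide by SN2 and, being the more stable carbanion, does not exchange with the vinyl iodide.

**Step 9**
Reactants: 16 2-[(2Z)-3-iodo-2-methylprop-2-en-1-yl]-1,3-dithiane
Product: 17 (1Z)-1-iodo-4,4-dimethoxy-2-methylbut-1-ene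
Conditions: PhI(OCOCF3)2 (1.5 equiv), MeOH, rt
Reagents that add atoms: methanol CO
Why: Oxidative dethioacetalisation with a hypervalent iodine reagent in methanol gives the dimethyl acetal directly, so the isomerisable β,γ-unsaturated aldehyde is never free.

**Step 10**
Reactants: 18 4-bromophenol
Product: 19 (4-bromophenoxy)(tert-butyl)dimethylsilane
Conditions: TBSCl, imidazole, DMF, rt
Reagents that add atoms: tert-butyl(chloro)dimethylsilane CC(C)(C)[Si](C)(C)Cl
Why: Standard silylation masks the phenol for the organolithium and acylation steps.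

**Step 11**
Reactants: 19 (4-bromophenoxy)(tert-butyl)dimethylsilane
Product: 21 4-[(tert-butyldimethylsilyl)oxy]benzoic acid, via aryllithium 20 (not isolated)
Conditions: n-BuLi, THF, −78 °C; CO2 (g); cold 1 M aq. HCl
Reagents that add atoms: carbon dioxide O=C=O
Why: Bromine–lithium exchange followed by carboxylation of the aryllithium.

**Step 12**
Reactants: 21 4-[(tert-butyldimethylsilyl)oxy]benzoic acid
Product: 22 4-[(tert-butyldimethylsilyl)oxy]benzoyl chloride
Conditions: (COCl)2, DMF (cat.), CH2Cl2, 0 °C → rt; evaporate, use crude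
Reagents that add atoms: oxalyl chloride O=C(Cl)C(Cl)=O
Why: Vilsmeier-type activation gives the acid chloride needed to acylate a hindered secondary alcohol.

**Step 13**
Reactants: 9 (3R)-3-(iodomethyl)-3-methyl-1-(propan-2-yl)cyclopent-1-ene; 17 (1Z)-1-iodo-4,4-dimethoxy-2-methylbut-1-ene
Product: 25 (3S)-3-[(2Z)-5,5-dimethoxy-3-methylpent-2-en-1-yl]-3-methyl-1-(propan-2-yl)cyclopent-1-ene, via alkyllithium 23 (not isolated), via alkylzinc chloride 24 (not isolated)
Conditions: t-BuLi (2.1 equiv), Et2O, −78 °C; ZnCl2 (THF), −78 °C → rt; 17, Pd(PPh3)4 (5 mol%), THF, rt → 40 °C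
Reagents that add atoms: none
Why: Negishi sp3–sp2 cross-coupling: iodine–lithium exchange, transmetalation to zinc, and palladium-catalysed coupling with retention of the Z geometry; the neopentyl zinc reagent has no β-hydrogen (the descriptor at C1 changes from R to S by priority only).

**Step 14**
Reactants: 25 (3S)-3-[(2Z)-5,5-dimethoxy-3-methylpent-2-en-1-yl]-3-methyl-1-(propan-2-yl)cyclopent-1-ene
Product: 27 (3Z)-3-methyl-5-[(1S)-1-methyl-3-(propan-2-yl)cyclopent-2-en-1-yl]pent-3-enal oxime, via aldehyde 26 (not isolated)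
Conditions: NH2OH·HCl (3 equiv), NaOAc (1.5 equiv), EtOH/H2O (4:1), 50 °C
Reagents that add atoms: hydroxylamine hydrochloride Cl.NO
Why: Mildly acidic acetal cleavage with in situ oxime condensation traps the β,γ-unsaturated aldehyde before it can isomerise; the oxime geometry is irrelevant.

**Step 15**
Reactants: 27 (3Z)-3-methyl-5-[(1S)-1-methyl-3-(propan-2-yl)cyclopent-2-en-1-yl]pent-3-enal oxime
Product: 29 (1S,4R,5S)-tricyclic 2-isoxazoline [O on C4; N=C6; C8=C9 retained], via nitrile oxide 28 (not isolated)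
Conditions: PhI(OAc)2 (1.2 equiv), CF3CO2H (5 mol%), MeOH/CH2Cl2, 0 °C → rt, slow addition of 27 (final 0.005 M)
Reagents that add atoms: none
Why: Intramolecular nitrile oxide–alkene (3+2) cycloaddition: C6 can reach C5 only from the cyclopentene face that carries the C10 tether, and oxygen adds suprafacially to the more substituted C4. C5–C6 and C4–O are therefore both cis to C10 and anti to the C1 methyl, which gives the cis ring fusion and the 4R carbinol centre.

**Step 16**
Reactants: 29 (1S,4R,5S)-tricyclic 2-isoxazoline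
Product: 31 (1S,4R,5R)-4-hydroxy-1,8-dimethyl-4-(propan-2-yl)bicyclo[5.3.0]dec-8-en-6-one (daucane locants), via hydroxy imine 30 (not isolated)
Conditions: Mo(CO)6 (1.2 equiv), MeCN/H2O (10:1), 80 °C
Reagents that add atoms: water O
Why: Reductive N–O cleavage by Mo(CO)6 and hydrolysis of the β-hydroxy imine unmask the β-hydroxy ketone under neutral conditions that leave the alkene and the C5 configuration alone.

**Step 17**
Reactants: 31 (1S,4R,5R)-4-hydroxy-1,8-dimethyl-4-(propan-2-yl)bicyclo[5.3.0]dec-8-en-6-one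
Product: 33 (1S,4R,5S,6R)-1,8-dimethyl-4-(propan-2-yl)bicyclo[5.3.0]dec-8-ene-4,6-diol (daucane locants), via boron chelate 32 (not isolated)
Conditions: Et2BOMe (1.2 equiv), THF/MeOH (4:1), −78 °C; NaBH4, −78 °C; AcOH; MeOH co-evaporation
Reagents that add atoms: none
Why: Narasaka–Prasad reduction: in the boron chelate between O4 and the C6 carbonyl, external hydride attacks from the side of H-5, away from the quaternary C1, giving the syn-1,3-diol (6R).

**Step 18**
Reactants: 33 (1S,4R,5S,6R)-1,8-dimethyl-4-(propan-2-yl)bicyclo[5.3.0]dec-8-ene-4,6-diol; 22 4-[(tert-butyldimethylsilyl)oxy]benzoyl chloride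
Product: 34 (1S,4R,5S,6R)-4-hydroxy-1,8-dimethyl-4-(propan-2-yl)bicyclo[5.3.0]dec-8-en-6-yl 4-[(tert-butyldimethylsilyl)oxy]benzoate
Conditions: pyridine, DMAP (0.2 equiv), CH2Cl2, 0 → 35 °C
Reagents that add atoms: none
Why: DMAP-catalysed acylation joins the two 17-atom fragments; only the secondary C6 hydroxyl reacts, the tertiary C4 hydroxyl being too hindered.

**Step 19**
Reactants: 34 (1S,4R,5S,6R)-4-hydroxy-1,8-dimethyl-4-(propan-2-yl)bicyclo[5.3.0]dec-8-en-6-yl 4-[(tert-butyldimethylsilyl)oxy]benzoate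
Product: 35 (1S,4R,5S,6R,8R,9S)-8,9-epoxy-4-hydroxy-1,8-dimethyl-4-(propan-2-yl)bicyclo[5.3.0]decan-6-yl 4-[(tert-butyldimethylsilyl)oxy]benzoate
Conditions: mCPBA (1.2 equiv), NaHCO3, CH2Cl2, 0 °C
Reagents that add atoms: 3-chloroperoxybenzoic acid OOC(=O)c1cccc(Cl)c1
Why: Prilezhaev epoxidation of the only alkene from the convex face of the cis-fused bicycle (the face of H-5 and the C1 methyl), anti to the aroyloxy group on C6 and to the folded cyclopentane, giving the 8R,9S epoxide.

**Step 20**
Reactants: 35 (1S,4R,5S,6R,8R,9S)-8,9-epoxy-4-hydroxy-1,8-dimethyl-4-(propan-2-yl)bicyclo[5.3.0]decan-6-yl 4-[(tert-butyldimethylsilyl)oxy]benzoate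
Product: 36 (1S,4R,5S,6R,8R,9S)-8,9-epoxy-4-hydroxy-1,8-dimethyl-4-(propan-2-yl)bicyclo[5.3.0]decan-6-yl 4-hydroxybenzoate (CNP0163817.4)
Conditions: Bu4NF (1.1 equiv), AcOH (1.2 equiv), THF, 0 °C
Reagents that add atoms: none
Why: Buffered fluoride cleaves the aryl silyl ether quickly and leaves the ester, epoxide and tertiary alcohol intact.

## Compound list

1 | 3-methoxycyclopent-2-en-1-one | COC1=CC(=O)CC1 | starting material
2 | lithium 3-methoxy-1-[(methoxymethoxy)methyl]cyclopent-2-en-1-olate (racemic) | [Li]OC1(COCOC)C=C(OC)CC1 | intermediate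
3 | 3-[(methoxymethoxy)methyl]cyclopent-2-en-1-one | COCOCC1=CC(=O)CC1 | intermediate
4 | dimethylaluminium enolate of (3R)-3-[(methoxymethoxy)methyl]-3-methylcyclopentanone (C4=C5 enolate) | C[Al](C)OC1=C[C@](C)(COCOC)CC1 | intermediate
5 | lithium trimethylaluminate enolate derived from 4 | [Li+].C[Al-](C)(C)OC1=C[C@](C)(COCOC)CC1 | intermediate
6 | (3R)-3-[(methoxymethoxy)methyl]-3-methylcyclopent-1-en-1-yl trifluoromethanesulfonate | FC(F)(F)S(=O)(=O)OC1=C[C@](C)(COCOC)CC1 | intermediate
7 | (3R)-3-(hydroxymethyl)-3-methylcyclopent-1-en-1-yl trifluoromethanesulfonate | FC(F)(F)S(=O)(=O)OC1=C[C@](C)(CO)CC1 | intermediate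
8 | [(1R)-1-methyl-3-(propan-2-yl)cyclopent-2-en-1-yl]methanol | CC(C)C1=C[C@](C)(CO)CC1 | intermediate
9 | (3R)-3-(iodomethyl)-3-methyl-1-(propan-2-yl)cyclopent-1-ene | CC(C)C1=C[C@](C)(CI)CC1 | intermediate
10 | prop-2-yn-1-ol | C#CCO | starting material
11 | (Z)-bromomagnesium 3-(bromomagnesio)-2-methylprop-2-en-1-olate | Br[Mg]OC/C(C)=C\[Mg]Br | intermediate
12 | (2Z)-3-iodo-2-methylprop-2-en-1-ol | OC/C(C)=C\I | intermediate
13 | (1Z)-3-bromo-1-iodo-2-methylprop-1-ene | BrC/C(C)=C\I | intermediate
14 | 1,3-dithiane | C1CSCSC1 | starting material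
15 | 2-lithio-1,3-dithiane | [Li]C1SCCCS1 | intermediate
16 | 2-[(2Z)-3-iodo-2-methylprop-2-en-1-yl]-1,3-dithiane | C1CSC(SC1)C/C(C)=C\I | intermediate
17 | (1Z)-1-iodo-4,4-dimethoxy-2-methylbut-1-ene | COC(OC)C/C(C)=C\I | intermediate
18 | 4-bromophenol | Oc1ccc(Br)cc1 | starting material
19 | (4-bromophenoxy)(tert-butyl)dimethylsilane | CC(C)(C)[Si](C)(C)Oc1ccc(Br)cc1 | intermediate
20 | {4-[(tert-butyldimethylsilyl)oxy]phenyl}lithium | [Li]c1ccc(O[Si](C)(C)C(C)(C)C)cc1 | intermediate
21 | 4-[(tert-butyldimethylsilyl)oxy]benzoic acid | OC(=O)c1ccc(O[Si](C)(C)C(C)(C)C)cc1 | intermediate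
22 | 4-[(tert-butyldimethylsilyl)oxy]benzoyl chloride | ClC(=O)c1ccc(O[Si](C)(C)C(C)(C)C)cc1 | intermediate
23 | {[(1R)-1-methyl-3-(propan-2-yl)cyclopent-2-en-1-yl]methyl}lithium | CC(C)C1=C[C@](C)(C[Li])CC1 | intermediate
24 | chloro{[(1R)-1-methyl-3-(propan-2-yl)cyclopent-2-en-1-yl]methyl}zinc | CC(C)C1=C[C@](C)(C[Zn]Cl)CC1 | intermediate
25 | (3S)-3-[(2Z)-5,5-dimethoxy-3-methylpent-2-en-1-yl]-3-methyl-1-(propan-2-yl)cyclopent-1-ene | CC(C)C1=C[C@](C)(C/C=C(/C)CC(OC)OC)CC1 | intermediate
26 | (3Z)-3-methyl-5-[(1S)-1-methyl-3-(propan-2-yl)cyclopent-2-en-1-yl]pent-3-enal | CC(C)C1=C[C@](C)(C/C=C(/C)CC=O)CC1 | intermediate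
27 | oxime of 26 (C=N geometry not defined) | CC(C)C1=C[C@](C)(C/C=C(/C)CC=NO)CC1 | intermediate
28 | (3Z)-3-methyl-5-[(1S)-1-methyl-3-(propan-2-yl)cyclopent-2-en-1-yl]pent-3-enenitrile N-oxide | CC(C)C1=C[C@](C)(C/C=C(/C)CC#[N+][O-])CC1 | intermediate
29 | (1S,4R,5S)-tricyclic 2-isoxazoline (cis-fused 5-7 carbocycle; O on C4, N=C6; C8=C9) | CC(C)[C@]1(ON=3)CC[C@@]2(C)CC=C(C)CC3[C@H]21 | intermediate
30 | (1S,4R,5S)-4-hydroxy-1,8-dimethyl-4-(propan-2-yl)bicyclo[5.3.0]dec-8-en-6-imine | CC(C)[C@]1(O)CC[C@@]2(C)CC=C(C)CC(=N)[C@H]21 | intermediate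
31 | (1S,4R,5R)-4-hydroxy-1,8-dimethyl-4-(propan-2-yl)bicyclo[5.3.0]dec-8-en-6-one | CC(C)[C@]1(O)CC[C@@]2(C)CC=C(C)CC(=O)[C@H]21 | intermediate
32 | O4-diethylboryl chelate of 31 | CC(C)[C@]1(OB(CC)CC)CC[C@@]2(C)CC=C(C)CC(=O)[C@H]21 | intermediate
33 | (1S,4R,5S,6R)-1,8-dimethyl-4-(propan-2-yl)bicyclo[5.3.0]dec-8-ene-4,6-diol | CC(C)[C@]1(O)CC[C@@]2(C)CC=C(C)C[C@@H](O)[C@H]21 | intermediate
34 | 6-O-{4-[(tert-butyldimethylsilyl)oxy]benzoyl} ester of 33 | CC(C)[C@]1(O)CC[C@@]2(C)CC=C(C)C[C@@H](OC(=O)c3ccc(O[Si](C)(C)C(C)(C)C)cc3)[C@H]21 | intermediate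
35 | (8R,9S)-epoxide of 34 | CC(C)[C@]1(O)CC[C@@]2(C)C[C@@H]3O[C@]3(C)C[C@@H](OC(=O)c3ccc(O[Si](C)(C)C(C)(C)C)cc3)[C@H]21 | intermediate
36 | (1S,4R,5S,6R,8R,9S)-8,9-epoxy-4-hydroxy-1,8-dimethyl-4-(propan-2-yl)bicyclo[5.3.0]decan-6-yl 4-hydroxybenzoate | CC(C)[C@]1(O)CC[C@@]2(C)C[C@@H]3O[C@]3(C)C[C@@H](OC(=O)c3ccc(O)cc3)[C@H]21 | target

## Step count and risks

Total step count: 20. Longest linear sequence: 13 (steps 1–5, then 13–20); the other branches are steps 6–9 and 10–12.

The three steps most likely to fail: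

Step 2 (asymmetric conjugate methylation with in-flask triflation). The enantioselectivity on this alkoxymethyl-substituted cyclopentenone and the trapping of an aluminium enolate are both uncertain. The fallback gives up catalytic control and resolves. Setting out from 3, Me2CuLi with Me3SiCl (THF, −78 °C) gives racemic trimethylsilyl enol ether F1. MeLi followed by PhNTf2 converts it into racemic triflate F2, and HCl/MeOH gives racemic hydroxy triflate F3. The iron-catalysed isopropyl coupling then gives racemic alcohol F4. Its enantiomers are separated by preparative chromatography on a chiral stationary phase, and the (R)-enantiomer is 8, where the route is rejoined.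

Step 15 (seven-membered ring by nitrile oxide cycloaddition). Ring closure may be slower than dimerisation of the nitrile oxide. The fallback avoids a free nitrile oxide. Setting out from 27, heating in 1,2-dichlorobenzene (180 °C, sealed tube) effects an intramolecular oxime–olefin cycloaddition through the N–H nitrone tautomer and gives N–H isoxazolidine F5, with the same tether-enforced cis fusion. Dehydrogenation with activated MnO2 (CH2Cl2, rt) then gives isoxazoline 29, where the route is rejoined.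

Step 19 (face selectivity of the epoxidation). The angular methyl and the aroyloxy group shield opposite faces, so the peracid may prefer the wrong face. The fallback inverts the outcome through a halohydrin. Setting out from 34, NBS in THF/H2O (0 °C) gives bromohydrin F6: the bromonium ion forms on the face the peracid prefers and water opens it at the tertiary C8 from the other side. DBU (CH2Cl2, rt) closes the ring with inversion at C9 and gives 35, where the route is rejoined.

## Further compounds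

F1 | step 2 | racemic {3-[(methoxymethoxy)methyl]-3-methylcyclopent-1-en-1-yl}oxy(trimethyl)silane | C[Si](C)(C)OC1=CC(C)(COCOC)CC1
F2 | step 2 | racemic 3-[(methoxymethoxy)methyl]-3-methylcyclopent-1-en-1-yl trifluoromethanesulfonate | FC(F)(F)S(=O)(=O)OC1=CC(C)(COCOC)CC1
F3 | step 2 | racemic 3-(hydroxymethyl)-3-methylcyclopent-1-en-1-yl trifluoromethanesulfonate | FC(F)(F)S(=O)(=O)OC1=CC(C)(CO)CC1
F4 | step 2 | racemic [1-methyl-3-(propan-2-yl)cyclopent-2-en-1-yl]methanol | CC(C)C1=CC(C)(CO)CC1
F5 | step 15 | (1S,4R,5S)-tricyclic N–H isoxazolidine (O on C4, NH on C6; C6 configuration immaterial) | CC(C)[C@]1(ON3)CC[C@@]2(C)CC=C(C)CC3[C@H]21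
F6 | step 19 | bromohydrin of 34 (Br on C9 on the face opposite H-5; OH on C8 on the face of H-5) | CC(C)[C@]1(O)CC[C@@]2(C)C[C@@H](Br)[C@@](O)(C)C[C@@H](OC(=O)c3ccc(O[Si](C)(C)C(C)(C)C)cc3)[C@H]21
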